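**Retrosynthetic overview**

- Target ⇒ hispidulin by sulfation of O7 and O4' (the O5–H is tied up in the hydrogen bond to the C4 carbonyl) ⇒ its 5,7,4'-tri-O-isopropyl ether, cleaved with BCl3 so that the C6 methyl ether stays.
- Ring C is the only ring made. Its O1–C8a bond is cut back to a 1,3-diaryl-1,3-diketone whose ring A carbon destined to become C8a still carries hydrogen (anodic C–H/O–H closure).
- Feature used: C8a of ring A is para to the methoxy-bearing C6 and meta to C5 and C7, so in the open chain it is the only free ortho C–H (C6) of a 2,4-diisopropoxy-3-methoxybenzoyl ring. A 3,4,5-trioxygenated benzoyl ring would close to the 6,7,8-pattern with C5 bare, so ring A must enter as the 2,3,4-isomer.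
- Diketone ⇒ crossed Claisen condensation of 2,4-diisopropoxy-3-methoxyacetophenone with methyl 4-isopropoxybenzoate; the ketone ⇒ 2-methoxyresorcinol by O-isopropylation, bromination at C4 and bromine–lithium exchange/acetylation.
- Ring order: rings A and B are bought as benzenes; ring C closes in step 6.

Key step: step 6

Assumption: the target is taken as the neutral bis(hydrogen sulfate) as drawn. It is set free from its pyridinium salt on an acidic resin at the end; aryl hydrogen sulfates of this kind are best handled cold or stored as a disodium salt.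

**Route**

Step 1
Reactants: 1 2-methoxyresorcinol (2-methoxybenzene-1,3-diol)
Product: 2 1,3-diisopropoxy-2-methoxybenzene
Conditions: 2-bromopropane (3 equiv), K2CO3 (3 equiv), DMF, 60 °C, N2
Reagents that add atoms: 2-bromopropane, CC(C)Br
Why: Williamson ether synthesis, in which both phenoxide oxygens of 1 are alkylated by the secondary bromide and the excess of halide makes up for its loss to propene by elimination.

Step 2
Reactants: 2 1,3-diisopropoxy-2-methoxybenzene
Product: 3 1-bromo-2,4-diisopropoxy-3-methoxybenzene
Conditions: NBS (1.0 equiv), MeCN, 0 °C → rt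
Reagents that add atoms: N-bromosuccinimide, O=C1CCC(=O)N1Br
Why: Electrophilic aromatic bromination should go to C4, which is ortho to one isopropoxy group and para to the other, whereas C5 is meta to both, and one equivalent of reagent should stop at the monobromide because bromine deactivates the ring.

Step 3
Reactants: 3 1-bromo-2,4-diisopropoxy-3-methoxybenzene; 4 N-methoxy-N-methylacetamide
Product: 6 1-(2,4-diisopropoxy-3-methoxyphenyl)ethan-1-one, via aryllithium 5 (not isolated)
Conditions: n-BuLi (1.05 equiv), THF, −78 °C; then 4 (1.3 equiv), −78 → 0 °C; aq. NH4Cl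
Reagents that add atoms: n-butyllithium, [Li]CCCC (supplies only the lithium of 5)
Why: Bromine–lithium exchange at −78 °C fixes the carbanion at the brominated carbon, and the aryllithium adds only once to the amide because the chelated tetrahedral adduct holds until the quench (Weinreb ketone synthesis).

Step 4
Reactants: 7 methyl 4-hydroxybenzoate
Product: 8 methyl 4-isopropoxybenzoate
Conditions: 2-bromopropane (2 equiv), K2CO3 (2 equiv), DMF, 60 °C
Reagents that add atoms: 2-bromopropane, CC(C)Br
Why: Williamson ether synthesis on an acidic para-acyl phenol, with the methyl ester untouched by carbonate in DMF.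

Step 5
Reactants: 6 1-(2,4-diisopropoxy-3-methoxyphenyl)ethan-1-one; 8 methyl 4-isopropoxybenzoate
Product: 10 1-(2,4-diisopropoxy-3-methoxyphenyl)-3-(4-isopropoxyphenyl)propane-1,3-dione, via lithium enolate 9 (not isolated)
Conditions: LiN(SiMe3)2 (2.5 equiv), THF, −78 °C; then 8 (1.2 equiv), −78 → 40 °C; 1 M HCl
Reagents that add atoms: lithium bis(trimethylsilyl)amide, [Li]N([Si](C)(C)C)[Si](C)(C)C (supplies only the lithium of 9)
Why: Crossed Claisen condensation, in which the lithium enolate of the methyl ketone is acylated on carbon by the non-enolisable ester and the extra base removes the acidic proton of the diketone, which pulls the equilibrium forward.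

Step 6
Reactants: 10 1-(2,4-diisopropoxy-3-methoxyphenyl)-3-(4-isopropoxyphenyl)propane-1,3-dione
Product: 11 5,7-diisopropoxy-2-(4-isopropoxyphenyl)-6-methoxy-4H-chromen-4-one
Conditions: graphite anode, Pt cathode, undivided cell, constant current 5 mA cm−2, 2.2 F mol−1, 2,6-lutidine (1 equiv), n-Bu4NPF6 (0.1 M), HFIP, 0.02 M, 25 °C
Reagents that add atoms: none
Why: Proposed new method: with 2,6-lutidine in HFIP the internal hydrogen bond of 10 is broken and the enol(ate) conjugated with ring A gives up one electron at graphite, so that spin and charge are shared between the dicarbonyl unit and the ortho and para carbons of ring A; the oxygen on the carbon next to ring B then bonds to the free ortho carbon C6, and a second electron and the C6 proton are lost to restore ring A while the cathode turns protons into H2. The closest known reaction types are the anodic dehydrogenative lactonisation of biaryl-2-carboxylic acids and the FeCl3-mediated oxidative closure of α-aryl ketone enols onto methoxyarenes to give benzofurans, but an enol oxygen of a 1,3-diketone has not been closed in this way onto an unfunctionalised ortho carbon to give a 4-pyranone. Ring C closes in the six-membered mode O1–C2=C3–C4–C4a–C8a by O-attack on the aryl carbon (6-endo with respect to the C4a–C8a bond), the only closure the tether allows because attack through the central carbon would need a four-membered ring. No stereocentre is formed. The step needs ring A over ring B and C–H over ipso substitution: C6 of ring A is para to the 3-methoxy group, which stabilises the cyclohexadienyl intermediate, and the 2- and 4-isopropoxy groups lower the oxidation potential of the ring A enol, whereas the ortho carbons of ring B lie meta to its single alkoxy group, and attack at the isopropoxy-bearing C2 cannot end in proton loss and should revert in non-nucleophilic HFIP. High dilution should hold back intermolecular aryl–aryl coupling, and the product should resist further oxidation because its enol oxygen is then locked in a vinylogous ester.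

Step 7
Reactants: 11 5,7-diisopropoxy-2-(4-isopropoxyphenyl)-6-methoxy-4H-chromen-4-one
Product: 12 hispidulin (5,7-dihydroxy-2-(4-hydroxyphenyl)-6-methoxy-4H-chromen-4-one)
Conditions: BCl3 (1 M in CH2Cl2, 6 equiv), CH2Cl2, −78 → 0 °C; then ice-water
Reagents that add atoms: none
Why: Lewis-acid ether cleavage, in which BCl3 ionises the three secondary isopropyl–oxygen bonds (the one at O5 first, through the chelate with the C4 carbonyl) to 2-chloropropane, while the methyl ether at C6 has no such SN1 path and should stay if the mixture is kept at or below 0 °C.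

Step 8
Reactants: 12 hispidulin
Product: 14 hispidulin 7,4'-disulfate (free bis(hydrogen sulfate)), via bis(pyridinium) disulfate 13 (not isolated)
Conditions: SO3·pyridine (6 equiv), pyridine, 25 → 40 °C; then Dowex 50W (H+ form), H2O/MeOH, 0 °C, freeze-drying
Reagents that add atoms: sulfur trioxide–pyridine complex, O=S(=O)([O-])[n+]1ccccc1
Why: O-sulfation of phenols with the sulfur trioxide–pyridine complex should take the 7- and 4'-hydroxyls, while the 5-hydroxyl is held in the hydrogen bond to the C4 carbonyl, and the strong-acid resin exchanges pyridinium for protons.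

**Compound list**

1 | 2-methoxyresorcinol (2-methoxybenzene-1,3-diol) | COc1c(O)cccc1O | starting material
2 | 1,3-diisopropoxy-2-methoxybenzene | COc1c(OC(C)C)cccc1OC(C)C | intermediate
3 | 1-bromo-2,4-diisopropoxy-3-methoxybenzene | COc1c(OC(C)C)ccc(Br)c1OC(C)C | intermediate
4 | N-methoxy-N-methylacetamide | CC(=O)N(C)OC | starting material
5 | (2,4-diisopropoxy-3-methoxyphenyl)lithium (not isolated) | [Li]c1ccc(OC(C)C)c(OC)c1OC(C)C | intermediate
6 | 1-(2,4-diisopropoxy-3-methoxyphenyl)ethan-1-one | CC(=O)c1ccc(OC(C)C)c(OC)c1OC(C)C | intermediate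
7 | methyl 4-hydroxybenzoate | COC(=O)c1ccc(O)cc1 | starting material
8 | methyl 4-isopropoxybenzoate | COC(=O)c1ccc(OC(C)C)cc1 | intermediate
9 | lithium 1-(2,4-diisopropoxy-3-methoxyphenyl)ethen-1-olate (not isolated) | [Li]OC(=C)c1ccc(OC(C)C)c(OC)c1OC(C)C | intermediate
10 | 1-(2,4-diisopropoxy-3-methoxyphenyl)-3-(4-isopropoxyphenyl)propane-1,3-dione (drawn as the diketo form; largely enolised) | COc1c(OC(C)C)ccc(C(=O)CC(=O)c2ccc(OC(C)C)cc2)c1OC(C)C | intermediate
11 | 5,7-diisopropoxy-2-(4-isopropoxyphenyl)-6-methoxy-4H-chromen-4-one | COc1c(OC(C)C)cc2oc(-c3ccc(OC(C)C)cc3)cc(=O)c2c1OC(C)C | intermediate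
12 | hispidulin (5,7-dihydroxy-2-(4-hydroxyphenyl)-6-methoxy-4H-chromen-4-one) | COc1c(O)cc2oc(-c3ccc(O)cc3)cc(=O)c2c1O | intermediate
13 | bis(pyridinium) salt of hispidulin 7,4'-disulfate (not isolated) | COc1c(OS(=O)(=O)[O-])cc2oc(-c3ccc(OS(=O)(=O)[O-])cc3)cc(=O)c2c1O.c1cc[nH+]cc1.c1cc[nH+]cc1 | intermediate
14 | hispidulin 7,4'-disulfate | COc1c(OS(=O)(=O)O)cc2oc(-c3ccc(OS(=O)(=O)O)cc3)cc(=O)c2c1O | target

**Step count**

Total steps: 8. Longest linear sequence: 7 (steps 1, 2, 3, 5, 6, 7, 8).

**Steps most likely to fail**

Step 6. The oxidised enol may not be captured at the ring A C–H, which is meta to both isopropoxy groups and activated only by the para methoxy group. Intermolecular aryl–aryl coupling at the more electron-rich C5, coupling through the central carbon, ipso attack with loss of an isopropyl group, or over-oxidation of ring A may then take over. The fallback uses known chemistry and closes ring C through a phenol oxygen (O1–C2 bond) instead. It sets out from 2 and comes back at 11. Sterically controlled C–H borylation of 2 ([Ir(OMe)(cod)]2, 4,4'-di-tert-butyl-2,2'-bipyridine, B2pin2, THF, 80 °C) should go to the only C–H without an ortho neighbour and give 2-(3,5-diisopropoxy-4-methoxyphenyl)-4,4,5,5-tetramethyl-1,3,2-dioxaborolane F1. Oxidation (H2O2, NaOH, THF, 0 °C) gives 3,5-diisopropoxy-4-methoxyphenol F2. Ortho C-acetylation (Ac2O, BF3·OEt2, Friedel–Crafts/Fries type) gives 1-(6-hydroxy-2,4-diisopropoxy-3-methoxyphenyl)ethan-1-one F3. Claisen–Schmidt condensation with commercial 4-isopropoxybenzaldehyde (KOH, EtOH) gives (E)-1-(6-hydroxy-2,4-diisopropoxy-3-methoxyphenyl)-3-(4-isopropoxyphenyl)prop-2-en-1-one F4. Oxidative cyclisation of this 2'-hydroxychalcone (catalytic I2, DMSO, 120 °C) gives flavone 11, and steps 7 and 8 follow unchanged.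

Step 8. Sulfation may stop at a monosulfate or spread to O5, and the free aryl hydrogen sulfates may hydrolyse autocatalytically during acidification and drying. The fallback carries the sulfates as neutral, chromatographable diesters. It sets out from 12 and comes back at 14. Treatment of 12 with 2,2,2-trichloroethyl chlorosulfate (Et3N, DMAP, THF, 0 °C) should give 5-hydroxy-6-methoxy-4-oxo-2-{4-[(2,2,2-trichloroethoxy)sulfonyloxy]phenyl}-4H-chromen-7-yl 2,2,2-trichloroethyl sulfate F5, which can be purified on silica. Reductive removal of both trichloroethyl groups (zinc dust, HCO2NH4, MeOH, rt) gives the diammonium salt of hispidulin 7,4'-disulfate F6, and passage through the acidic resin as in step 8 gives 14.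

Step 5. C-acylation may stall because the para-alkoxy ester is a weak acceptor and the product consumes base, leaving self-condensation of the ketone to compete. The fallback reaches the same oxidation level by addition and oxidation. It sets out from 6 and comes back at 10. The lithium enolate 9 (LiN(SiMe3)2, THF, −78 °C) is added to commercial 4-isopropoxybenzaldehyde to give racemic 1-(2,4-diisopropoxy-3-methoxyphenyl)-3-hydroxy-3-(4-isopropoxyphenyl)propan-1-one F7. Oxidation of the secondary alcohol with 2-iodoxybenzoic acid (EtOAc, 75 °C) gives diketone 10.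

Further compounds
F1 | step 6 | 2-(3,5-diisopropoxy-4-methoxyphenyl)-4,4,5,5-tetramethyl-1,3,2-dioxaborolane | COc1c(OC(C)C)cc(B2OC(C)(C)C(C)(C)O2)cc1OC(C)C
F2 | step 6 | 3,5-diisopropoxy-4-methoxyphenol | COc1c(OC(C)C)cc(O)cc1OC(C)C
F3 | step 6 | 1-(6-hydroxy-2,4-diisopropoxy-3-methoxyphenyl)ethan-1-one | CC(=O)c1c(O)cc(OC(C)C)c(OC)c1OC(C)C
F4 | step 6 | (E)-1-(6-hydroxy-2,4-diisopropoxy-3-methoxyphenyl)-3-(4-isopropoxyphenyl)prop-2-en-1-one | COc1c(OC(C)C)cc(O)c(C(=O)/C=C/c2ccc(OC(C)C)cc2)c1OC(C)C
F5 | step 8 | 5-hydroxy-6-methoxy-4-oxo-2-{4-[(2,2,2-trichloroethoxy)sulfonyloxy]phenyl}-4H-chromen-7-yl 2,2,2-trichloroethyl sulfate | COc1c(OS(=O)(=O)OCC(Cl)(Cl)Cl)cc2oc(-c3ccc(OS(=O)(=O)OCC(Cl)(Cl)Cl)cc3)cc(=O)c2c1O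
F6 | step 8 | diammonium salt of hispidulin 7,4'-disulfate | COc1c(OS(=O)(=O)[O-])cc2oc(-c3ccc(OS(=O)(=O)[O-])cc3)cc(=O)c2c1O.[NH4+].[NH4+]
F7 | step 5 | 1-(2,4-diisopropoxy-3-methoxyphenyl)-3-hydroxy-3-(4-isopropoxyphenyl)propan-1-one (racemic) | COc1c(OC(C)C)ccc(C(=O)CC(O)c2ccc(OC(C)C)cc2)c1OC(C)C
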